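If a catalyst runs a steady round, the time it sits in each form on one turn tells me where to find it.

substrate 0.85 M; partner 3.00 equiv; free catalyst 10 mol%; added ligand 73 mM

    substrate + free catalyst → catalyst intermediate A (k1 = 0.0752 L mol⁻¹ min⁻¹)
    catalyst intermediate A → catalyst intermediate B (k2 = 0.494 min⁻¹)
    partner + catalyst intermediate B → catalyst intermediate C (k3 = 0.00536 L mol⁻¹ min⁻¹)
    catalyst intermediate C → released group + catalyst intermediate D (k4 = 0.0868 min⁻¹)
    catalyst intermediate D → free catalyst + target (k5 = 0.210 min⁻¹)
    free catalyst + added ligand ⇌ idle complex, settled at all times (K6 = 20.8 L mol⁻¹)
    partner → decomposed reagent (k7 = 5.84 × 10⁻⁴ min⁻¹)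

- the form that holds most of the catalyst when 10 % of the substrate are converted (catalyst intermediate C / catalyst intermediate D / free catalyst / catalyst intermediate A / idle complex / catalyst intermediate B)
- its share of the catalyst then

I turned every constant into a time at the charged amounts and read them from fastest to slowest. The balance with added ligand is kept at once, so it stood below every other rung, and with added ligand as charged the idle complex held 1.5 times the free catalyst. Catalyst intermediate A lasted 2.02 min, catalyst intermediate D 4.76 min, catalyst intermediate C 11.5 min and free catalyst 15.6 min, and the balance added 23.8 min in the idle complex, which stands outside the round. Catalyst intermediate B, waiting for partner at c(partner) as charged, lasted 73.2 min, longer than any other form, so I took it as the resting state. Its share came to 55.9 %; this dwell share, a form's sitting time over the sum of sitting times of a whole turn, needs the forms filled and the charges still near their start. By my estimate the forms filled in about 25.6 min, shorter than the 1.20 h of the look, and partner decays over 28.5 h, far longer than that look, so I kept the charged amounts.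

The forecast said catalyst intermediate B at 56 %, in its words “catalyst piles up in intermediate B”. The simulation gave catalyst intermediate B at 56.8 %, 0.90 percentage points above my 55.9 %.

In this flask the exit from catalyst intermediate B ran at 0.82 h⁻¹ with partner as charged, slower than the steps out of catalyst intermediates A, C and D, the lowest of which ran at 5.2 h⁻¹. At 15.0 h, with substrate at 44.0 %, partner at 46.5 % and added ligand at 80.1 % of their charges, the same dwell share came to 62.0 %, and the flask then held 61.6 % of its catalyst as catalyst intermediate B.

The constants used here were drawn at random within sensible limits, and the outcome is calculated.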